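## Retrosynthetic overview
1. Feature: ring B is a fully substituted phloroglucinol. C4a sits between two oxygens (O1 on C8a, OH on C5) and a third OH is on C7. Ring C may close only on the C8a oxygen, so the three oxygens must be formed in different states.
2. Ring B is cut at C4a–C8a and C5–C6. Cyclobutenone 17 supplies C6, C7, C8 and C8a (with the ring A–CH2 group on C8), and ethoxyacetylene 18 supplies C4a and C5. Together they give phenol 23 with C8a–OH free, C5–OEt, C7–OSi and C4a–H.
3. 17 comes from a [2+2] of the ring A aldoketene 16 with silyl ynol ether 15. Ring A is elaborated from 2-methylphloroglucinol by C-acylation, para-O-methylation, formylation, benzylation and a two-carbon homologation.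
4. Ring order: ring A (bought), four-membered ring (step 8), ring B (step 9), ring C (C4a acylation and oxa-Michael closure by C8a–OH, steps 10–11), then fluoride and BCl3.

Key step: step 9

Remark 1: ArA = 2,4-bis(benzyloxy)-6-methoxy-5-methyl-3-(2-methylpropanoyl)phenyl. This is protected ring A, bonded through the carbon that carries the bridge CH2 in the target.
Remark 2: the target has no stereocentre. Compounds 17, 20 and 22 are racemic, and their sp3 ring carbons become aromatic carbons.
Remark 3: ester-to-ynolate homologation inserts one carbon. The methyl-bearing ynol ether (future C6–CH3) therefore needs ethyl acetate as the ester; a propionate would put an ethyl group on C6.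

## Route

Step 1
Reactants: 1 2-methylphloroglucinol; 2 isobutyryl chloride
Product: 3 1-(2,4,6-trihydroxy-3-methylphenyl)-2-methylpropan-1-one
Conditions: AlCl3 (3.5 equiv), CH2Cl2–PhNO2, 0 → 45 °C; aq. HCl
Reagents that add atoms: none
Why: Friedel–Crafts C-acylation of a phloroglucinol, in which the two free ring carbons of 1 are equivalent so only one monoacyl product can form, and the new acyl group deactivates the ring towards a second acylation.

Step 2
Reactants: 3 1-(2,4,6-trihydroxy-3-methylphenyl)-2-methylpropan-1-one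
Product: 4 1-(2,6-dihydroxy-4-methoxy-3-methylphenyl)-2-methylpropan-1-one
Conditions: Me2SO4 (1.0 equiv), K2CO3 (1.1 equiv), acetone, rt → 40 °C
Reagents that add atoms: dimethyl sulfate COS(=O)(=O)OC
Why: Williamson-type O-methylation with one equivalent of a hard electrophile, selective because the OH para to the ketone is the most acidic and the only one that cannot hydrogen-bond to the carbonyl oxygen.

Step 3
Reactants: 4 1-(2,6-dihydroxy-4-methoxy-3-methylphenyl)-2-methylpropan-1-one
Product: 6 2,4-dihydroxy-6-methoxy-5-methyl-3-(2-methylpropanoyl)benzaldehyde, via aryl iminium chloride 5 (not isolated)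
Conditions: POCl3 (1.2 equiv), DMF (1.5 equiv), EtOAc, 0 °C → rt; then H2O, rt
Reagents that add atoms: N,N-dimethylformamide CN(C)C=O; water O
Why: Vilsmeier–Haack formylation at the single free ring carbon (ortho to OH and OMe, para to OH), which at room temperature should react faster than the chelated, branched ketone enolises.

Step 4
Reactants: 6 2,4-dihydroxy-6-methoxy-5-methyl-3-(2-methylpropanoyl)benzaldehyde
Product: 7 2,4-bis(benzyloxy)-6-methoxy-5-methyl-3-(2-methylpropanoyl)benzaldehyde (ArA–CHO)
Conditions: BnBr (3 equiv), K2CO3 (4 equiv), DMF, 60 °C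
Reagents that add atoms: benzyl bromide BrCc1ccccc1
Why: Williamson etherification in a dipolar aprotic solvent, where warm carbonate overcomes the hydrogen bonds of both chelated phenols, and benzyl is chosen because it withstands amine base, ketene chemistry and 105 °C yet is removed by BCl3.

Step 5
Reactants: 7 ArA–CHO
Product: 10 3-(ArA)propanoic acid, via arylidene Meldrum's acid 8 (not isolated), via arylmethyl Meldrum's acid 9 (not isolated)
Conditions: Meldrum's acid (1.1 equiv), HCO2H–Et3N (5:2), 95–100 °C; aq. HCl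
Reagents that add atoms: Meldrum's acid CC1(C)OC(=O)CC(=O)O1; water O
Why: One-pot Knoevenagel condensation, conjugate hydride transfer from formate, and hydrolysis–decarboxylation of the Meldrum's acid adduct, which adds the two carbons without touching the hindered ketone or the benzyl ethers.

Step 6
Reactants: 10 3-(ArA)propanoic acid
Product: 11 3-(ArA)propanoyl chloride
Conditions: (COCl)2 (1.5 equiv), DMF (cat.), CH2Cl2, 0 °C → rt; evaporate and use at once
Reagents that add atoms: oxalyl chloride ClC(=O)C(Cl)=O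
Why: DMF-catalysed acid chloride formation under mild conditions, and since ring A is hexasubstituted no intramolecular Friedel–Crafts closure can occur.

Step 7
Reactants: 12 ethyl acetate
Product: 15 triisopropyl(prop-1-yn-1-yloxy)silane, via lithium dibromoenolate 13 (not isolated), via lithium propynolate 14 (not isolated)
Conditions: CH2Br2 (1.1 equiv), lithium 2,2,6,6-tetramethylpiperidide (2.2 equiv), THF, −78 °C; 12; n-BuLi, −78 → 0 °C; i-Pr3SiCl, −78 °C → rt
Reagents that add atoms: dibromomethane BrCBr; chlorotriisopropylsilane CC(C)[Si](Cl)(C(C)C)C(C)C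
Why: Kowalski ester homologation stopped at the ynolate, in which LiCHBr2 adds to 12, enolate 13 undergoes Br–Li exchange and a 1,2-methyl shift with loss of LiBr to give 14, and the bulky chlorosilane traps 14 on oxygen rather than on carbon.

Step 8
Reactants: 11 3-(ArA)propanoyl chloride; 15 triisopropyl(prop-1-yn-1-yloxy)silane
Product: 17 4-(ArA-methyl)-2-methyl-3-(triisopropylsilyloxy)cyclobut-2-en-1-one (racemic), via aldoketene 16 (not isolated)
Conditions: 15 (1.5 equiv), Et3N (1.3 equiv), CH2Cl2, reflux; 11 added slowly by syringe pump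
Reagents that add atoms: none
Why: Dehydrochlorination gives aldoketene 16, kept dilute by slow addition and intercepted by the electron-rich ynol ether in a ketene–alkyne [2+2] cycloaddition in which the nucleophilic methyl-bearing alkyne carbon bonds to the ketene carbonyl carbon, so methyl ends on C2, OSi on C3 and ArA–CH2 on C4, whose stereocentre forms racemic and is erased in step 9.

Step 9
Reactants: 17 4-(ArA-methyl)-2-methyl-3-(triisopropylsilyloxy)cyclobut-2-en-1-one; 18 ethoxyacetylene
Product: 23 2-(ArA-methyl)-5-ethoxy-4-methyl-3-(triisopropylsilyloxy)phenol (chromanone numbering: C8a–OH, C4a–H, C5–OEt, C6–CH3, C7–OSi, C8–CH2ArA), via vinylketene 19 (not isolated), via alkenylcyclobutenone 20 (not isolated), via dienylketene 21 (not isolated), via cyclohexadienone 22 (not isolated)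
Conditions: 18 (4 equiv, in two portions), PhMe (0.5 M), sealed tube, 100–105 °C
Reagents that add atoms: none
Why: Heating cleaves the C1–C4 bond of 17 by conrotatory 4π opening, the C4 substituent turning outward, to give vinylketene 19, whose ketene C=C adds 18 in a [2+2] to give 20; this reopens (4π) to dienylketene 21, which closes to 22 and tautomerises to phenol 23. This is the Danheiser benzannulation of a cyclobutenone with an alkoxyalkyne, a known reaction type applied here to a 3-silyloxy-2,4-disubstituted cyclobutenone. The net new bonds are C4a–C8a (terminal alkyne carbon to ketene carbonyl carbon) and C5–C6 (ethoxy-bearing carbon to ketene alpha carbon), and ring B closes by a disrotatory 6π electrocyclisation that re-forms the old C1–C4 bond as C8a–C8. No stereocentre survives, because the racemic sp3 carbons of 17, 20 and 22 all become aromatic carbons. The [2+2] regioselectivity follows from the polarisation of 18, whose nucleophilic unsubstituted carbon attacks the electrophilic ketene carbonyl carbon, which puts H on C4a and OEt on C5. The ketene oxygen emerges as the only free hydroxyl (C8a); the temperature stays below the range in which 18 loses ethylene, and the excess of 18 competes with 23 for vinylketene 19.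

Step 10
Reactants: 23 ring B phenol; 24 3,3-dimethylacryloyl chloride
Product: 25 1-[3-(ArA-methyl)-6-ethoxy-2-hydroxy-5-methyl-4-(triisopropylsilyloxy)phenyl]-3-methylbut-2-en-1-one
Conditions: 24 (1.2 equiv), TiCl4 (2.2 equiv), CH2Cl2, −78 → −30 °C; ice–aq. HCl
Reagents that add atoms: none
Why: Friedel–Crafts acylation directed by the aryloxytitanium trichloride formed at C8a–OH, where C4a is the only unsubstituted aromatic carbon in the molecule, lies ortho to OH and OEt and para to OSi, and should be nucleophilic enough to react at low temperature, which spares the benzyl and silyl ethers.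

Step 11
Reactants: 25 C4a senecioyl phenol
Product: 26 8-(ArA-methyl)-5-ethoxy-2,2,6-trimethyl-7-(triisopropylsilyloxy)chroman-4-one
Conditions: DBU (0.2 equiv), CH2Cl2, rt
Reagents that add atoms: none
Why: Base-catalysed 6-endo-trig oxa-Michael addition that can use only the C8a hydroxyl because C5 is blocked as its ethyl ether, so only the 6-methyl-8-benzyl chromanone can form, and C2 with its two methyl groups is not a stereocentre.

Step 12
Reactants: 26 silyl-protected chromanone
Product: 27 8-(ArA-methyl)-5-ethoxy-7-hydroxy-2,2,6-trimethylchroman-4-one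
Conditions: Bu4NF (1.2 equiv), AcOH (1.2 equiv), THF, 0 °C
Reagents that add atoms: none
Why: Fluoride-induced cleavage of the aryl silyl ether, buffered with acetic acid to suppress retro-oxa-Michael opening and run while C5 is still etherified so that ring C cannot reclose on the C5 oxygen.

Step 13
Reactants: 27 8-(ArA-methyl)-5-ethoxy-7-hydroxy-2,2,6-trimethylchroman-4-one
Product: 28 mallopallidol
Conditions: BCl3 (6 equiv), pentamethylbenzene (4 equiv), CH2Cl2, −78 → 0 °C; then H2O
Reagents that add atoms: none
Why: Lewis acid ether cleavage in which BCl3 chelated between C4=O and the peri C5–OEt releases chloroethane and both benzyl ethers ortho to the isobutyryl carbonyl are cleaved with pentamethylbenzene trapping the benzyl cation, while the ring A methoxy group is para to its carbonyl, cannot chelate, and should persist at or below 0 °C.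

## Compound list
1 | 2-methylphloroglucinol | Cc1c(O)cc(O)cc1O | starting material
2 | isobutyryl chloride | CC(C)C(Cl)=O | starting material
3 | 1-(2,4,6-trihydroxy-3-methylphenyl)-2-methylpropan-1-one | CC(C)C(=O)c1c(O)cc(O)c(C)c1O | intermediate
4 | 1-(2,6-dihydroxy-4-methoxy-3-methylphenyl)-2-methylpropan-1-one | CC(C)C(=O)c1c(O)cc(OC)c(C)c1O | intermediate
5 | aryl(dimethyl)iminium chloride of 6 (not isolated) | CC(C)C(=O)c1c(O)c(C=[N+](C)C)c(OC)c(C)c1O.[Cl-] | intermediate
6 | 2,4-dihydroxy-6-methoxy-5-methyl-3-(2-methylpropanoyl)benzaldehyde | CC(C)C(=O)c1c(O)c(C=O)c(OC)c(C)c1O | intermediate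
7 | 2,4-bis(benzyloxy)-6-methoxy-5-methyl-3-(2-methylpropanoyl)benzaldehyde | CC(C)C(=O)c1c(OCc2ccccc2)c(C=O)c(OC)c(C)c1OCc1ccccc1 | intermediate
8 | 5-(ArA-methylidene)-2,2-dimethyl-1,3-dioxane-4,6-dione (not isolated) | CC(C)C(=O)c1c(OCc2ccccc2)c(C=C2C(=O)OC(C)(C)OC2=O)c(OC)c(C)c1OCc1ccccc1 | intermediate
9 | 5-(ArA-methyl)-2,2-dimethyl-1,3-dioxane-4,6-dione (not isolated) | CC(C)C(=O)c1c(OCc2ccccc2)c(CC2C(=O)OC(C)(C)OC2=O)c(OC)c(C)c1OCc1ccccc1 | intermediate
10 | 3-(ArA)propanoic acid | CC(C)C(=O)c1c(OCc2ccccc2)c(CCC(=O)O)c(OC)c(C)c1OCc1ccccc1 | intermediate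
11 | 3-(ArA)propanoyl chloride | CC(C)C(=O)c1c(OCc2ccccc2)c(CCC(=O)Cl)c(OC)c(C)c1OCc1ccccc1 | intermediate
12 | ethyl acetate | CCOC(C)=O | starting material
13 | lithium 1,1-dibromoprop-1-en-2-olate (not isolated) | CC([O-])=C(Br)Br.[Li+] | intermediate
14 | lithium prop-1-yn-1-olate (not isolated) | CC#C[O-].[Li+] | intermediate
15 | triisopropyl(prop-1-yn-1-yloxy)silane | CC#CO[Si](C(C)C)(C(C)C)C(C)C | intermediate
16 | 3-(ArA)prop-1-en-1-one, the aldoketene (not isolated) | CC(C)C(=O)c1c(OCc2ccccc2)c(CC=C=O)c(OC)c(C)c1OCc1ccccc1 | intermediate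
17 | 4-(ArA-methyl)-2-methyl-3-(triisopropylsilyloxy)cyclobut-2-en-1-one (racemic) | CC1=C(O[Si](C(C)C)(C(C)C)C(C)C)C(Cc2c(OC)c(C)c(OCc3ccccc3)c(C(=O)C(C)C)c2OCc2ccccc2)C1=O | intermediate
18 | ethoxyacetylene | CCOC#C | starting material
19 | (3Z)-5-(ArA)-2-methyl-3-(triisopropylsilyloxy)penta-1,3-dien-1-one (not isolated) | O=C=C(C)/C(O[Si](C(C)C)(C(C)C)C(C)C)=C/Cc1c(OC)c(C)c(OCc2ccccc2)c(C(=O)C(C)C)c1OCc1ccccc1 | intermediate
20 | 3-ethoxy-4-methyl-4-[(1Z)-3-(ArA)-1-(triisopropylsilyloxy)prop-1-enyl]cyclobut-2-en-1-one (racemic, not isolated) | CCOC1=CC(=O)C1(C)/C(O[Si](C(C)C)(C(C)C)C(C)C)=C/Cc2c(OC)c(C)c(OCc3ccccc3)c(C(=O)C(C)C)c2OCc2ccccc2 | intermediate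
21 | (3E,5Z)-7-(ArA)-3-ethoxy-4-methyl-5-(triisopropylsilyloxy)hepta-1,3,5-trien-1-one (not isolated) | O=C=C/C(OCC)=C(C)\C(O[Si](C(C)C)(C(C)C)C(C)C)=C\Cc1c(OC)c(C)c(OCc2ccccc2)c(C(=O)C(C)C)c1OCc1ccccc1 | intermediate
22 | 6-(ArA-methyl)-3-ethoxy-4-methyl-5-(triisopropylsilyloxy)cyclohexa-2,4-dien-1-one (racemic, not isolated) | CCOC1=CC(=O)C(Cc2c(OC)c(C)c(OCc3ccccc3)c(C(=O)C(C)C)c2OCc2ccccc2)C(O[Si](C(C)C)(C(C)C)C(C)C)=C1C | intermediate
23 | 2-(ArA-methyl)-5-ethoxy-4-methyl-3-(triisopropylsilyloxy)phenol | CCOc1cc(O)c(Cc2c(OC)c(C)c(OCc3ccccc3)c(C(=O)C(C)C)c2OCc2ccccc2)c(O[Si](C(C)C)(C(C)C)C(C)C)c1C | intermediate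
24 | 3,3-dimethylacryloyl chloride | CC(C)=CC(=O)Cl | starting material
25 | 1-[3-(ArA-methyl)-6-ethoxy-2-hydroxy-5-methyl-4-(triisopropylsilyloxy)phenyl]-3-methylbut-2-en-1-one | CCOc1c(C(=O)C=C(C)C)c(O)c(Cc2c(OC)c(C)c(OCc3ccccc3)c(C(=O)C(C)C)c2OCc2ccccc2)c(O[Si](C(C)C)(C(C)C)C(C)C)c1C | intermediate
26 | 8-(ArA-methyl)-5-ethoxy-2,2,6-trimethyl-7-(triisopropylsilyloxy)chroman-4-one | CCOc1c(C)c(O[Si](C(C)C)(C(C)C)C(C)C)c(Cc2c(OC)c(C)c(OCc3ccccc3)c(C(=O)C(C)C)c2OCc2ccccc2)c2OC(C)(C)CC(=O)c12 | intermediate
27 | 8-(ArA-methyl)-5-ethoxy-7-hydroxy-2,2,6-trimethylchroman-4-one | CCOc1c(C)c(O)c(Cc2c(OC)c(C)c(OCc3ccccc3)c(C(=O)C(C)C)c2OCc2ccccc2)c2OC(C)(C)CC(=O)c12 | intermediate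
28 | mallopallidol | COc1c(C)c(O)c(C(=O)C(C)C)c(O)c1Cc1c(O)c(C)c(O)c2c1OC(C)(C)CC2=O | target

## Step count and risks
Total step count: 13. Longest linear sequence: 12 (steps 1–6 and 8–13); step 7 is a one-step side branch.

**Steps most likely to fail**

1. **Step 9.**
   - What may go wrong: the 3-silyloxy group stabilises 17 as a vinylogous silyl ester. The first 4π opening may then need a temperature at which 18 fragments by retro-ene loss of ethylene.
   - The vinylketene may also acylate the phenol as it forms. A proton and silyl shift may move the ring double bond of 17 towards the benzyl-bearing carbon before opening.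
   - Fallback: ring B is taken from the phloroglucinol pool and the bridge is made by Friedel–Crafts benzylation. It sets out from 7 and 1.
   - NaBH4 in MeOH–THF at 0 °C should reduce only the aldehyde of 7, since the ketone is shielded by two ortho ethers, to 1-[2,6-bis(benzyloxy)-3-(hydroxymethyl)-4-methoxy-5-methylphenyl]-2-methylpropan-1-one F1.
   - Separately, 1 and 3,3-dimethylacrylic acid in MeSO3H–P2O5 should give 5,7-dihydroxy-2,2,6-trimethylchroman-4-one F2. It must be separated from its 8-methyl isomer, which is the cost of giving up the oxygen differentiation.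
   - Catalytic p-toluenesulfonic acid in CH2Cl2 at 0 °C ionises F1 to a cation stabilised by three alkoxy groups. C8 of F2, its only free ring carbon, should capture it to give the ring A dibenzyl ether of mallopallidol F3.
   - Hydrogenolysis (H2, Pd/C, EtOAc) brings the fallback back to the route at 28.

2. **Step 8.**
   - What may go wrong: amine-catalysed dimerisation of the aldoketene may outrun its cycloaddition to the hindered silyl ynol ether.
   - Fallback: a more electrophilic and less dimerisation-prone chloroketene is used, then reductive dechlorination. It sets out from 10.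
   - The dianion of 10 (lithium diisopropylamide, 2.2 equiv, THF, −78 °C) is chlorinated with CCl4 to give racemic 2-chloro-3-(ArA)propanoic acid F4.
   - Oxalyl chloride with catalytic DMF converts this into 2-chloro-3-(ArA)propanoyl chloride F5.
   - Et3N in the presence of 15 generates the alkylchloroketene 2-chloro-3-(ArA)prop-1-en-1-one F6. It should add to 15 with the same regiochemistry to give racemic 4-chloro-4-(ArA-methyl)-2-methyl-3-(triisopropylsilyloxy)cyclobut-2-en-1-one F7.
   - Zn dust with AcOH and TMEDA in EtOH removes the chlorine, and the fallback returns to the route at 17.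

3. **Step 10.**
   - What may go wrong: O-acylation of the phenol followed by conjugate ring closure on carbon would give a chroman-2-one skeleton.
   - Chelation-assisted loss of a ring A benzyl group, with benzyl transfer to C4a before acylation, is also possible.
   - Fallback: ring C is built without any Lewis acid by an aryl propargyl ether Claisen route. It sets out from 23.
   - Alkylation of the lone C8a–OH with 3-chloro-3-methylbut-1-yne (CuCl2 cat., DBU, MeCN, 0 °C) gives the 1,1-dimethylpropargyl aryl ether F8.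
   - Heating in xylene at 140 °C triggers a [3,3] shift to C4a (the only free ortho carbon), a 1,5-hydrogen shift and oxa-6π closure. The product is 8-(ArA-methyl)-5-ethoxy-2,2,6-trimethyl-7-(triisopropylsilyloxy)-2H-chromene F9.
   - Mukaiyama hydration (Mn(dpm)3 cat., PhSiH3, O2, i-PrOH) places OH on the benzylic C4 to give the racemic chroman-4-ol F10.
   - Dess–Martin periodinane oxidises it, and the fallback returns to the route at 26.

Further compounds
F1 | step 9 | 1-[2,6-bis(benzyloxy)-3-(hydroxymethyl)-4-methoxy-5-methylphenyl]-2-methylpropan-1-one | CC(C)C(=O)c1c(OCc2ccccc2)c(CO)c(OC)c(C)c1OCc1ccccc1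
F2 | step 9 | 5,7-dihydroxy-2,2,6-trimethylchroman-4-one | Cc1c(O)cc2OC(C)(C)CC(=O)c2c1O
F3 | step 9 | ring A dibenzyl ether of mallopallidol | COc1c(C)c(OCc2ccccc2)c(C(=O)C(C)C)c(OCc2ccccc2)c1Cc1c(O)c(C)c(O)c2c1OC(C)(C)CC2=O
F4 | step 8 | 2-chloro-3-(ArA)propanoic acid (racemic) | CC(C)C(=O)c1c(OCc2ccccc2)c(CC(Cl)C(=O)O)c(OC)c(C)c1OCc1ccccc1
F5 | step 8 | 2-chloro-3-(ArA)propanoyl chloride (racemic) | CC(C)C(=O)c1c(OCc2ccccc2)c(CC(Cl)C(=O)Cl)c(OC)c(C)c1OCc1ccccc1
F6 | step 8 | 2-chloro-3-(ArA)prop-1-en-1-one (chloroketene, formed in the flask) | CC(C)C(=O)c1c(OCc2ccccc2)c(CC(Cl)=C=O)c(OC)c(C)c1OCc1ccccc1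
F7 | step 8 | 4-chloro-4-(ArA-methyl)-2-methyl-3-(triisopropylsilyloxy)cyclobut-2-en-1-one (racemic) | CC1=C(O[Si](C(C)C)(C(C)C)C(C)C)C(Cl)(Cc2c(OC)c(C)c(OCc3ccccc3)c(C(=O)C(C)C)c2OCc2ccccc2)C1=O
F8 | step 10 | 1,1-dimethylpropargyl ether of 23 | C#CC(C)(C)Oc1cc(OCC)c(C)c(O[Si](C(C)C)(C(C)C)C(C)C)c1Cc1c(OC)c(C)c(OCc2ccccc2)c(C(=O)C(C)C)c1OCc1ccccc1
F9 | step 10 | 8-(ArA-methyl)-5-ethoxy-2,2,6-trimethyl-7-(triisopropylsilyloxy)-2H-chromene | CCOc1c(C)c(O[Si](C(C)C)(C(C)C)C(C)C)c(Cc2c(OC)c(C)c(OCc3ccccc3)c(C(=O)C(C)C)c2OCc2ccccc2)c2OC(C)(C)C=Cc12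
F10 | step 10 | 8-(ArA-methyl)-5-ethoxy-2,2,6-trimethyl-7-(triisopropylsilyloxy)chroman-4-ol (racemic) | CCOc1c(C)c(O[Si](C(C)C)(C(C)C)C(C)C)c(Cc2c(OC)c(C)c(OCc3ccccc3)c(C(=O)C(C)C)c2OCc2ccccc2)c2OC(C)(C)CC(O)c12
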